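## Analysis of the target

Atom labels used throughout: the dihydrobenzofuran is O1, C2, C3, C3a, C4 to C7, C7a; the oxolane is O1', C2' to C5'.

- The target is a 2,3-dihydro-1-benzofuran with a 4-hydroxyphenyl group on C2, a 3,5-dihydroxyphenyl group on C3 and a hydroxyl on C6. C4 carries an oxolane bonded through C3', with 4-hydroxyphenyl groups on C2' and C5' and a 3,5-dihydroxyphenyl group on C4'.
- There are six stereocentres. C2 and C3 are trans (2S,3S). In the oxolane the aryl on C2', the benzofuranyl on C3' and the aryl on C4' lie on one face and the aryl on C5' on the other (2'R,3'R,4'S,5'R). Only the C4–C3' bond relates the two sets.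
- The molecule has eight free phenols and three benzylic C–O bonds (C2–O1, C2'–O1', C5'–O1'), each para to a phenol oxygen. Acid opens such bonds through quinone-methide-type cations and would let the crowded all-cis C2'/C3'/C4' array relax, so the last operations must be neutral.
- The central benzene ring is a fully differentiated 1,2,3,5-tetrasubstituted arene whose two bulkiest groups sit on the neighbouring carbons C3a and C4. The oxolane adds four contiguous aryl-bearing centres.
- The strategy rests on the central ring: O1 on C7a and the hydroxyl on C6 are meta to each other, and the carbon substituent on C4 is meta to both. This is the pattern of an aromatised 5-substituted cyclohexane-1,3-dione, and its carbonyl carbon C7a can be the carbonyl carbon of a γ-butyrolactone that already holds O1, C2, C3 and C3a.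
- The C2/C3 pair can therefore be set on a simple five-membered lactone, and the benzene ring grown onto it.

## Retrosynthetic reasoning

**27 to 25.** The eight benzyl groups are removed and two hydrogens are taken from C2' and C3', which leaves the enol ether 25 (the free octaphenol 26 lies between them). The cut is placed here because one neutral hydrogenation can then finish the synthesis. Forward, both hydrogens must add to C2'=C3' from the face away from the C4' aryl, which gives the all-cis array that no equilibrating method would give.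

**25 to 22 and 24.** The bonds C3'–C4' and O1'–C5' are cut. This releases an intact stilbene, 24, which is tribenzylated 23, and an α-diazo ketone, 22, whose carbene carbon is C3' and whose ketone oxygen is O1'. The polarity fits: the 4-benzyloxyphenyl end of 24 carries positive charge best, so C5' takes the oxygen and C4' the carbon. The forward step must give the 4',5'-trans ring in the right absolute sense.

**22 to 21, and 21 to 18 and 19.** The diazo group on C3' comes from the methylene of ketone 21. That ketone is cut at C3'–C2', through the enamine 20, into aldehyde 18 and the phosphonate 19. Reagent 19 delivers C2' with its aryl and its oxygen as an acyl anion equivalent and is made from 1.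

**18 to 17 to 15.** The benzyl group on the C6 oxygen is removed to give 17. The benzene ring is then taken back one oxidation level to enone 15, in which C6 is a ketone, O1–C7a=C7 an enol ether and the aldehyde is masked as its acetal (the phenol 16 lies between them). The forward step is a dehydrogenation that erases the sp3 centres C3a and C4.

**15 to 9 and 12 (key disconnection).** The bonds C3a–C4 and C7–C7a are cut, and the O1–C7a enol ether is read back as the acyl C–O bond of a lactone. This leaves lactone 9, which holds both stereocentres, and the achiral enone 12, which supplies C4 to C7 and C3'. The substitution pattern of the arene is then fixed by connectivity and not by the selectivity of an aromatic substitution, and the crowded C3a–C4 bond is made between two sp3 carbons. Forward, the enolate of 9 must add 1,4 (13), the methyl ketone must acylate on the lactone carbonyl (14), and the freed hydroxyl must close again on C7a.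

**12 to 10 and 11.** The C=C bond is cut by olefination.

**9 to 5 and 6.** The C3–aryl bond is cut. The aryl group, as the Grignard reagent 7 made from 6, adds to the butenolide 5 anti to the aryl on the future C2, which gives the trans pair. The enolate is trapped as 8.

**5 to 3 to 1 and 2.** The lactone comes from the Z-enoate 4, and this from alkynol 3. The carbinol–alkyne bond is cut, and its formation is the one catalyst-controlled step from which the whole absolute configuration of the benzofuran half derives.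

## Alternatives that were turned down

**Alternative 1:**
- *Disconnection and key step.* This plan cuts the central arene at C3a–C3 and C4–C3'. An aryne, released by a fluoride source from the silyl triflate A3, inserts into the C(α)–C(O) bond of the β-keto ester A2. The product is the ortho-acyl arylacetate A1.
- *For it.* Both bonds on the crowded C3a/C4 edge form at once. The alkoxy group next to the aryne steers the regiochemistry, and the reaction class is well established.
- *Where it is stronger.* The acetate arm of A1 already holds C3' and C2' at the right oxidation level, so the aryl ketone needed for the oxolane is one acyl substitution away. The chosen route needs steps 8 and 9 for the same ketone. A1 is also reached in fewer steps than 15.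
- *Against it.* A1 is achiral: C3 is a diaryl ketone carbon, and C2 and its aryl are missing. The two benzyl ethers on the C6 and C7a oxygens are nearly equivalent, yet only the C7a oxygen may be unveiled to close O1–C2. The trans C2/C3 pair must then be created in absolute sense on a flat, hindered ketone. The key step closes no ring and sets no stereocentre.
- *Comparison.* The chosen strategy pays with a less precedented cascade. In return it brings C2 and C3 in enantiopure form from the first step, and it never has to tell the two ring oxygens apart, since one arrives as the lactone oxygen and the other as the ketone oxygen.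

**Alternative 2:**
- *Disconnection and key step.* This plan cuts C3'–C4' and O1'–C5' and makes that cut the centre of the synthesis. The rhodium carbene from the diazo ketone A5 adds to the tribenzylated stilbene A6 and gives the dihydrofuran A4. A4, A5 and A6 are the same structures as 25, 22 and 24.
- *For it.* The step is convergent, its regiochemistry follows cation stability, the two new centres come out trans, and a whole stilbene unit is used unchanged.
- *Against it.* As the carrier of the plan it puts all weight on a carbene step that has to win against insertion into benzylic C–H bonds and against the neighbouring aryl ring. It also leaves open how A5, a 2,3-trans dihydrobenzofuran with a carbon substituent on C4, is obtained. Conventional arene chemistry would start from a symmetric resorcinol, desymmetrise it and set C2/C3 late.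
- *Comparison.* On the oxolane this alternative is exactly as strong as the chosen route, which uses the same annulation as step 12. No advantage can be claimed there. What the chosen strategy adds is a defined, stereocontrolled origin for the benzofuran half. The price is a route with two steps that lack close precedent, not one.

**Alternative 3:**
- *Disconnection and key step.* This plan cuts C3–C3a and O1–C2. A silver oxidant takes one electron from the 4-hydroxystilbene A8 in the presence of the oxolanyl resorcinol A9. The radical bonds through its C3 carbon to ring carbon C3a of A9, and the neighbouring phenol adds to the quinone methide carbon C2 to give A7.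
- *For it.* It is the shortest and most convergent plan. It follows the presumed biogenesis, gives the trans ring under thermodynamic control, and leaves free exactly the hydroxyls that are awkward to differentiate otherwise. On step count it is clearly stronger than the chosen route.
- *Against it.*
  - The phenoxyl radical of A8 should couple with itself faster than with A9, because the resorcinol ring of A9 is not part of a 4-hydroxystilbene and is not activated as the complementary radical.
  - The ring carbon that must bond lies next to the bulky oxolane, while the position between the two hydroxyls is open.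
  - The new C2/C3 pair forms without absolute control relative to the four oxolane centres, so two trans diastereomers are expected.
  - A9 with its all-cis array must be made first, so the hardest part of the target is not addressed, and the most valuable intermediate is spent in the least selective step.
- *Comparison.* The chosen route is longer, but each of its C–C bonds is formed in a polar reaction of defined regiochemistry, and C2/C3 are fixed by a catalyst at the start.

Key step: step 5

Remark: the ligand in step 1 is written as (S,S) on the assumption that this hand gives the R carbinol; if a test run shows the opposite sense, the mirror-image ligand is used and nothing else changes. The hand of the catalyst that gives the (4'R,5'R) ring in a test run is used in step 12.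

## Route

Step 1
Reactants: 1 4-(benzyloxy)benzaldehyde; 2 methyl propiolate
Product: 3 methyl (R)-4-[4-(benzyloxy)phenyl]-4-hydroxybut-2-ynoate
Conditions: Me2Zn (3 equiv), (S,S)-ProPhenol [2,6-bis{[(S)-2-(hydroxydiphenylmethyl)pyrrolidin-1-yl]methyl}-4-methylphenol] (10 mol %), toluene, 0 °C; aq. NH4Cl
Reagents that add atoms: none
Why: Zinc–ProPhenol catalysed asymmetric alkynylation of an aryl aldehyde; the dinuclear zinc alkoxide binds the aldehyde and the zinc acetylide and delivers the alkynyl group to one carbonyl face, which sets the carbinol centre that becomes C2.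

Step 2
Reactants: 3
Product: 5 (S)-5-[4-(benzyloxy)phenyl]furan-2(5H)-one, via Z-hydroxy enoate 4 (not isolated)
Conditions: H2 (1 atm), Pd/CaCO3 poisoned with Pb(OAc)2, quinoline, EtOAc, 20 °C; then PPTS (5 mol %), toluene, 40 °C
Reagents that add atoms: none
Why: Semihydrogenation on lead-poisoned palladium gives the Z-enoate, whose hydroxyl lactonises onto the cis ester under mild acid; the aryl benzyl ether is not cleaved by the poisoned catalyst and the stereocentre is not touched (its descriptor changes only because the priorities change).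

Step 3
Reactants: 5; 6 1-bromo-3,5-bis(benzyloxy)benzene
Product: 9 (4R,5S)-4-[3,5-bis(benzyloxy)phenyl]-5-[4-(benzyloxy)phenyl]oxolan-2-one, via aryl Grignard reagent 7 (not isolated), via silyl ketene acetal 8 (not isolated)
Conditions: 6, Mg, THF, 45 °C; then CuBr·SMe2 (10 mol %), Me3SiCl (2 equiv), 5, THF, −78 °C; 1 M HCl work-up
Reagents that add atoms: none
Why: Copper-catalysed, chlorosilane-accelerated conjugate addition of an aryl Grignard reagent to a butenolide; the aryl group enters anti to the aryl on C5, which sets the 4,5-trans pair (the later C2/C3), and trapping of the enolate as 8 keeps base away from the acidic C5–H of unreacted 5.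

Step 4
Reactants: 10 2,2-dimethoxyacetaldehyde; 11 1-(triphenyl-λ5-phosphanylidene)propan-2-one
Product: 12 (E)-5,5-dimethoxypent-3-en-2-one
Conditions: CH2Cl2, 20 °C (10 used as its commercial aqueous solution)
Reagents that add atoms: none
Why: Wittig olefination with a stabilised acyl ylide gives the E enone and leaves the acetal untouched.

Step 5
Reactants: 9; 12
Product: 15 (2S,3R)-3-[3,5-bis(benzyloxy)phenyl]-2-[4-(benzyloxy)phenyl]-4-(dimethoxymethyl)-3,3a,4,5-tetrahydro-1-benzofuran-6(2H)-one (epimers at C3a and C4), via Michael adduct 13 (not isolated), via hydroxy diketone 14 (not isolated)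
Conditions: LiN(SiMe3)2 (1.1 equiv), THF, −78 °C; 12 (1.3 equiv), −78 to 0 °C; KOt-Bu (2 equiv), t-BuOH–THF, 0 to 25 °C; AcOH; then PPTS (10 mol %), 4 Å molecular sieves, toluene, 60 °C
Reagents that add atoms: none
Why: Proposed new method: the lithium enolate of 9 (lactone α-carbon, the later C3a) adds to the β-carbon of 12 and gives 13 once any carbonyl adduct has reverted by retro-aldol; t-butoxide then moves the ketone enolate to the methyl side, which attacks the lactone carbonyl and expels the C2 alkoxide to give the diketonate of 14, and after acidification the C2 hydroxyl adds to the former lactone carbonyl and dehydration gives the vinylogous ester 15. The closest known reactions are the Michael–Claisen synthesis of cyclohexane-1,3-diones from malonate or ester enolates and methyl enones (the dimedone synthesis) and the Hauser–Kraus annulation, in which a lactone carbonyl is the acyl acceptor; a plain butyrolactone as donor and acyl partner with reclosure in the same pot has not been described. The carbocycle closes 6-exo-trig (enolate carbon C7 on the lactone carbonyl C7a) and the dihydrofuran closes 5-exo-trig (hydroxyl on the C7a carbonyl) followed by loss of water. The new centres C3a and C4 form without control and need none, because both become aromatic carbons in step 6. C2 and C3 are never deprotonated or ionised, so the trans pair of 9 is carried over unchanged. The step needs conjugate addition to win over carbonyl addition and proton transfer, and it needs acylation from the methyl side; the first is secured by the reversibility of the aldol addition against the irreversible later steps, the second by ring size (the other enolate could only close a four-membered ring) and by the stable cyclic β-diketonate, which drains all equilibria. The acetal is inert to base and to the anhydrous pyridinium acid.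

Step 6
Reactants: 15
Product: 17 (2S,3S)-3-[3,5-bis(benzyloxy)phenyl]-2-[4-(benzyloxy)phenyl]-6-hydroxy-2,3-dihydro-1-benzofuran-4-carbaldehyde, via phenol acetal 16 (not isolated)
Conditions: Pd(O2CCF3)2 (5 mol %), 2-(dimethylamino)pyridine (10 mol %), TsOH·H2O (20 mol %), O2 (1 atm), DMSO, 80 °C; then 1 M HCl, THF, 20 °C
Reagents that add atoms: water, O
Why: Palladium-catalysed aerobic dehydrogenation of a cyclohexenone to a phenol: a divalent palladium enolate forms at C5, β-hydride loss from C4 gives the cross-conjugated dienone, and this tautomerises to the phenol 16 by loss of the C3a hydrogen; aqueous acid then hydrolyses the dimethyl acetal, which the sulfonic acid may already have begun to cleave, so both forms converge on 17.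

Step 7
Reactants: 17
Product: 18 (2S,3S)-6-(benzyloxy)-3-[3,5-bis(benzyloxy)phenyl]-2-[4-(benzyloxy)phenyl]-2,3-dihydro-1-benzofuran-4-carbaldehyde
Conditions: BnBr, K2CO3, DMF, 20 °C
Reagents that add atoms: benzyl bromide, BrCc1ccccc1
Why: Williamson etherification of the only free phenol; the aldehyde has no α-hydrogen and C2/C3 are not acidic towards carbonate.

Step 8
Reactants: 1
Product: 19 diphenyl {[4-(benzyloxy)phenyl](phenylamino)methyl}phosphonate (racemic)
Conditions: PhNH2, (PhO)2P(O)H, i-PrOH, 20 °C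
Reagents that add atoms: aniline, Nc1ccccc1; diphenyl phosphite, O=[PH](Oc1ccccc1)Oc1ccccc1
Why: Kabachnik–Fields condensation (imine formation, then addition of the P–H bond); the stereocentre is lost in the next step.

Step 9
Reactants: 18; 19
Product: 21 2-{(2S,3S)-6-(benzyloxy)-3-[3,5-bis(benzyloxy)phenyl]-2-[4-(benzyloxy)phenyl]-2,3-dihydro-1-benzofuran-4-yl}-1-[4-(benzyloxy)phenyl]ethan-1-one, via N-phenyl enamine 20 (not isolated)
Conditions: Cs2CO3, THF–i-PrOH (4:1), 20 °C; then 3 M HCl, THF, 20 °C
Reagents that add atoms: water, O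
Why: Horner–Wadsworth–Emmons olefination with an α-anilinophosphonate gives the enamine 20, which aqueous acid hydrolyses to the aryl benzyl ketone; the phosphonate acts as an aroyl anion equivalent, so the C3'–C2' bond and the C2' oxygen arrive in one operation.

Step 10
Reactants: 21
Product: 22 2-{(2S,3S)-6-(benzyloxy)-3-[3,5-bis(benzyloxy)phenyl]-2-[4-(benzyloxy)phenyl]-2,3-dihydro-1-benzofuran-4-yl}-1-[4-(benzyloxy)phenyl]-2-diazoethan-1-one
Conditions: 4-AcNHC6H4SO2N3, DBU, MeCN, 0 to 20 °C
Reagents that add atoms: 4-acetamidobenzenesulfonyl azide, CC(=O)Nc1ccc(cc1)S(=O)(=O)N=[N+]=[N-]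
Why: Regitz diazo transfer to a methylene that is activated by both the ketone and the aryl ring.

Step 11
Reactants: 23 resveratrol
Product: 24 (E)-1,3-bis(benzyloxy)-5-{2-[4-(benzyloxy)phenyl]ethenyl}benzene
Conditions: BnBr, K2CO3, DMF, 60 °C
Reagents that add atoms: benzyl bromide, BrCc1ccccc1
Why: Exhaustive Williamson benzylation of the three phenols; the E double bond is not affected.

Step 12
Reactants: 22; 24
Product: 25 (2S,3S)-6-(benzyloxy)-3-[3,5-bis(benzyloxy)phenyl]-2-[4-(benzyloxy)phenyl]-4-{(4R,5R)-4-[3,5-bis(benzyloxy)phenyl]-2,5-bis[4-(benzyloxy)phenyl]-4,5-dihydrofuran-3-yl}-2,3-dihydro-1-benzofuran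
Conditions: Rh2(PTAD)4 [dirhodium tetrakis((1-adamantyl)(phthalimido)acetate)] (2 mol %; the enantiomer that delivers the (4'R,5'R) ring), 24 (3 equiv), CH2Cl2, 0 to 25 °C, 22 added slowly
Reagents that add atoms: none
Why: Proposed new method: the rhodium carbene from 22 is attacked by the stilbene carbon that bears the 3,5-bis(benzyloxy)phenyl group, because this leaves the positive charge on the carbon stabilised by the 4-benzyloxyphenyl group, and the oxygen of the rhodium enolate then closes on that cation (5-membered ring) to give the C2'=C3' enol ether with the two new aryl groups trans, the arrangement reached by rotation in the zwitterion before closure. The closest known reactions are the rhodium-carbene formal [3+2] annulation of diazo carbonyl compounds with enol ethers and the cyclopropanation of styrenes by α-aryl-α-diazo ketones followed by Cloke–Wilson ring expansion; an acyclic aryl diazo ketone with a 1,2-diarylethene has not been shown. The absolute sense at C4' and C5' relative to C2/C3 is left to the chiral carboxylate ligands, and the two possible trans products are diastereomers that should be separable by chromatography.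

Step 13
Reactants: 25
Product: 27 5-[(2S,3S)-4-[(2R,3R,4S,5R)-4-(3,5-dihydroxyphenyl)-2,5-bis(4-hydroxyphenyl)oxolan-3-yl]-6-hydroxy-2-(4-hydroxyphenyl)-2,3-dihydro-1-benzofuran-3-yl]benzene-1,3-diol, via octaphenol dihydrofuran 26 (not isolated)
Conditions: H2 (5 bar), 10% Pd/C (acid-free), EtOAc–MeOH (1:1), 25 °C
Reagents that add atoms: none
Why: Heterogeneous hydrogenation: the eight aryl benzyl ethers are hydrogenolysed first, then both hydrogens add to C2'=C3' from the same face, the one opposite to the allylic C4' aryl, which sets C2' and C3' cis to each other and to C4'. The neutral medium spares the three cyclic benzylic C–O bonds, which are secondary and far slower to cleave than aryl benzyl ethers.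

## Compound list

1 | 4-(benzyloxy)benzaldehyde | O=Cc1ccc(OCc2ccccc2)cc1 | starting material
2 | methyl propiolate | C#CC(=O)OC | starting material
3 | methyl (R)-4-[4-(benzyloxy)phenyl]-4-hydroxybut-2-ynoate | COC(=O)C#C[C@H](O)c1ccc(OCc2ccccc2)cc1 | intermediate
4 | methyl (S,Z)-4-[4-(benzyloxy)phenyl]-4-hydroxybut-2-enoate | COC(=O)/C=C\[C@H](O)c1ccc(OCc2ccccc2)cc1 | intermediate
5 | (S)-5-[4-(benzyloxy)phenyl]furan-2(5H)-one | O=C1C=C[C@@H](c2ccc(OCc3ccccc3)cc2)O1 | intermediate
6 | 1-bromo-3,5-bis(benzyloxy)benzene | Brc1cc(OCc2ccccc2)cc(OCc2ccccc2)c1 | starting material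
7 | [3,5-bis(benzyloxy)phenyl]magnesium bromide | Br[Mg]c1cc(OCc2ccccc2)cc(OCc2ccccc2)c1 | intermediate
8 | (2S,3R)-3-[3,5-bis(benzyloxy)phenyl]-2-[4-(benzyloxy)phenyl]-5-[(trimethylsilyl)oxy]-2,3-dihydrofuran | C[Si](C)(C)OC1=C[C@H](c2cc(OCc3ccccc3)cc(OCc3ccccc3)c2)[C@@H](c2ccc(OCc3ccccc3)cc2)O1 | intermediate
9 | (4R,5S)-4-[3,5-bis(benzyloxy)phenyl]-5-[4-(benzyloxy)phenyl]oxolan-2-one | O=C1C[C@H](c2cc(OCc3ccccc3)cc(OCc3ccccc3)c2)[C@@H](c2ccc(OCc3ccccc3)cc2)O1 | intermediate
10 | 2,2-dimethoxyacetaldehyde | COC(OC)C=O | starting material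
11 | 1-(triphenyl-λ5-phosphanylidene)propan-2-one | CC(=O)C=P(c1ccccc1)(c1ccccc1)c1ccccc1 | starting material
12 | (E)-5,5-dimethoxypent-3-en-2-one | CC(=O)/C=C/C(OC)OC | intermediate
13 | (4R,5S)-4-[3,5-bis(benzyloxy)phenyl]-5-[4-(benzyloxy)phenyl]-3-(1,1-dimethoxy-4-oxopentan-2-yl)oxolan-2-one (epimers at C3 and in the side chain) | CC(=O)CC(C(OC)OC)C1C(=O)O[C@H](c2ccc(OCc3ccccc3)cc2)[C@H]1c1cc(OCc2ccccc2)cc(OCc2ccccc2)c1 | intermediate
14 | 4-{(1R,2S)-1-[3,5-bis(benzyloxy)phenyl]-2-[4-(benzyloxy)phenyl]-2-hydroxyethyl}-5-(dimethoxymethyl)cyclohexane-1,3-dione (epimers at the ring carbons) | O=C1CC(=O)C(C(C1)C(OC)OC)[C@H](c1cc(OCc2ccccc2)cc(OCc2ccccc2)c1)[C@H](O)c1ccc(OCc2ccccc2)cc1 | intermediate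
15 | (2S,3R)-3-[3,5-bis(benzyloxy)phenyl]-2-[4-(benzyloxy)phenyl]-4-(dimethoxymethyl)-3,3a,4,5-tetrahydro-1-benzofuran-6(2H)-one (epimers at C3a and C4) | O=C1C=C2O[C@H](c3ccc(OCc4ccccc4)cc3)[C@@H](c3cc(OCc4ccccc4)cc(OCc4ccccc4)c3)C2C(C(OC)OC)C1 | intermediate
16 | (2S,3S)-3-[3,5-bis(benzyloxy)phenyl]-2-[4-(benzyloxy)phenyl]-4-(dimethoxymethyl)-2,3-dihydro-1-benzofuran-6-ol | COC(OC)c1cc(O)cc2O[C@H](c3ccc(OCc4ccccc4)cc3)[C@@H](c3cc(OCc4ccccc4)cc(OCc4ccccc4)c3)c12 | intermediate
17 | (2S,3S)-3-[3,5-bis(benzyloxy)phenyl]-2-[4-(benzyloxy)phenyl]-6-hydroxy-2,3-dihydro-1-benzofuran-4-carbaldehyde | O=Cc1cc(O)cc2O[C@H](c3ccc(OCc4ccccc4)cc3)[C@@H](c3cc(OCc4ccccc4)cc(OCc4ccccc4)c3)c12 | intermediate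
18 | (2S,3S)-6-(benzyloxy)-3-[3,5-bis(benzyloxy)phenyl]-2-[4-(benzyloxy)phenyl]-2,3-dihydro-1-benzofuran-4-carbaldehyde | O=Cc1cc(OCc5ccccc5)cc2O[C@H](c3ccc(OCc4ccccc4)cc3)[C@@H](c3cc(OCc4ccccc4)cc(OCc4ccccc4)c3)c12 | intermediate
19 | diphenyl {[4-(benzyloxy)phenyl](phenylamino)methyl}phosphonate (racemic) | O=P(Oc1ccccc1)(Oc1ccccc1)C(Nc1ccccc1)c1ccc(OCc2ccccc2)cc1 | intermediate
20 | N-(2-{(2S,3S)-6-(benzyloxy)-3-[3,5-bis(benzyloxy)phenyl]-2-[4-(benzyloxy)phenyl]-2,3-dihydro-1-benzofuran-4-yl}-1-[4-(benzyloxy)phenyl]ethenyl)aniline (double-bond geometry not defined) | c1ccccc1NC(c1ccc(OCc2ccccc2)cc1)=Cc1cc(OCc5ccccc5)cc2O[C@H](c3ccc(OCc4ccccc4)cc3)[C@@H](c3cc(OCc4ccccc4)cc(OCc4ccccc4)c3)c12 | intermediate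
21 | 2-{(2S,3S)-6-(benzyloxy)-3-[3,5-bis(benzyloxy)phenyl]-2-[4-(benzyloxy)phenyl]-2,3-dihydro-1-benzofuran-4-yl}-1-[4-(benzyloxy)phenyl]ethan-1-one | O=C(Cc1cc(OCc5ccccc5)cc2O[C@H](c3ccc(OCc4ccccc4)cc3)[C@@H](c3cc(OCc4ccccc4)cc(OCc4ccccc4)c3)c12)c1ccc(OCc2ccccc2)cc1 | intermediate
22 | 2-{(2S,3S)-6-(benzyloxy)-3-[3,5-bis(benzyloxy)phenyl]-2-[4-(benzyloxy)phenyl]-2,3-dihydro-1-benzofuran-4-yl}-1-[4-(benzyloxy)phenyl]-2-diazoethan-1-one | O=C(C(=[N+]=[N-])c1cc(OCc5ccccc5)cc2O[C@H](c3ccc(OCc4ccccc4)cc3)[C@@H](c3cc(OCc4ccccc4)cc(OCc4ccccc4)c3)c12)c1ccc(OCc2ccccc2)cc1 | intermediate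
23 | resveratrol, 5-[(E)-2-(4-hydroxyphenyl)ethenyl]benzene-1,3-diol | Oc1ccc(/C=C/c2cc(O)cc(O)c2)cc1 | starting material
24 | (E)-1,3-bis(benzyloxy)-5-{2-[4-(benzyloxy)phenyl]ethenyl}benzene | c1ccccc1COc1ccc(/C=C/c2cc(OCc3ccccc3)cc(OCc3ccccc3)c2)cc1 | intermediate
25 | (2S,3S)-6-(benzyloxy)-3-[3,5-bis(benzyloxy)phenyl]-2-[4-(benzyloxy)phenyl]-4-{(4R,5R)-4-[3,5-bis(benzyloxy)phenyl]-2,5-bis[4-(benzyloxy)phenyl]-4,5-dihydrofuran-3-yl}-2,3-dihydro-1-benzofuran | c1(C3=C(c4ccc(OCc5ccccc5)cc4)O[C@@H](c4ccc(OCc5ccccc5)cc4)[C@@H]3c3cc(OCc4ccccc4)cc(OCc4ccccc4)c3)cc(OCc3ccccc3)cc2O[C@H](c3ccc(OCc4ccccc4)cc3)[C@@H](c3cc(OCc4ccccc4)cc(OCc4ccccc4)c3)c12 | intermediate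
26 | 5-[(2S,3S)-4-[(4R,5R)-4-(3,5-dihydroxyphenyl)-2,5-bis(4-hydroxyphenyl)-4,5-dihydrofuran-3-yl]-6-hydroxy-2-(4-hydroxyphenyl)-2,3-dihydro-1-benzofuran-3-yl]benzene-1,3-diol | c1(C3=C(c4ccc(O)cc4)O[C@@H](c4ccc(O)cc4)[C@@H]3c3cc(O)cc(O)c3)cc(O)cc2O[C@H](c3ccc(O)cc3)[C@@H](c3cc(O)cc(O)c3)c12 | intermediate
27 | 5-[(2S,3S)-4-[(2R,3R,4S,5R)-4-(3,5-dihydroxyphenyl)-2,5-bis(4-hydroxyphenyl)oxolan-3-yl]-6-hydroxy-2-(4-hydroxyphenyl)-2,3-dihydro-1-benzofuran-3-yl]benzene-1,3-diol (CNP0202577.4) | Oc1ccc([C@H]2Oc3cc(O)cc([C@H]4[C@@H](c5cc(O)cc(O)c5)[C@H](c5ccc(O)cc5)O[C@H]4c4ccc(O)cc4)c3[C@@H]2c2cc(O)cc(O)c2)cc1 | target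

## Step count and uncertain steps

Total step count: 13. Longest linear sequence: 10 steps (steps 1, 2, 3, 5, 6, 7, 9, 10, 12, 13).

**Step 5 (key step, no direct precedent).**
- *What may go wrong.* The lactone enolate is hindered and the acceptor is β-substituted, so carbonyl addition or proton transfer from the methyl ketone may win over conjugate addition. The enone may oligomerise once t-butoxide is present. The Claisen closure may stall because the expelled alkoxide re-adds to the diketone.
- *Fallback (known chemistry, from 9 back to 15).* Lactone 9 is opened with MeNH(OMe)·HCl and AlMe3 to (3R,4S)-3-[3,5-bis(benzyloxy)phenyl]-4-[4-(benzyloxy)phenyl]-4-hydroxy-N-methoxy-N-methylbutanamide F1. This is silylated at once (t-BuMe2SiOSO2CF3, 2,6-lutidine) to (3R,4S)-3-[3,5-bis(benzyloxy)phenyl]-4-[4-(benzyloxy)phenyl]-4-[(tert-butyldimethylsilyl)oxy]-N-methoxy-N-methylbutanamide F2. Its amide enolate (LiN(i-Pr)2, THF, −78 °C) adds 1,4 to 12, as amide enolates do with enones. KOt-Bu then closes the ring by acylation of the methyl ketone enolate on the N-methoxy-N-methylamide, giving 4-{(1R,2S)-1-[3,5-bis(benzyloxy)phenyl]-2-[4-(benzyloxy)phenyl]-2-[(tert-butyldimethylsilyl)oxy]ethyl}-5-(dimethoxymethyl)cyclohexane-1,3-dione F3. n-Bu4NF frees 14, and PPTS in toluene closes it to 15.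

**Step 12 (no direct precedent).**
- *What may go wrong.* The carbene may insert into benzylic C–H bonds of the many benzyl ethers. It may be captured within the molecule by the electron-rich aryl ring on C3, which would close a six-membered ring. The zwitterion may close through carbon (cyclopropanation) and not through oxygen. Induction at C4'/C5' relative to C2/C3 may be low.
- *Fallback (known chemistry, from 21 back to 25).*
  - Henry condensation of 3,5-bis(benzyloxy)benzaldehyde with nitromethane gives (E)-1,3-bis(benzyloxy)-5-(2-nitroethenyl)benzene F4.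
  - Base-catalysed Michael addition of ketone 21 (DBU, THF) to F4 puts the C3'–C4' bond in place without regiochemical doubt. It gives (3S)-2-{(2S,3S)-6-(benzyloxy)-3-[3,5-bis(benzyloxy)phenyl]-2-[4-(benzyloxy)phenyl]-2,3-dihydro-1-benzofuran-4-yl}-3-[3,5-bis(benzyloxy)phenyl]-1-[4-(benzyloxy)phenyl]-4-nitrobutan-1-one F5 together with its C4' epimer, which is removed by chromatography.
  - An oxidative Nef reaction (KOt-Bu, then dimethyldioxirane, −78 °C) gives (2S)-3-{(2S,3S)-6-(benzyloxy)-3-[3,5-bis(benzyloxy)phenyl]-2-[4-(benzyloxy)phenyl]-2,3-dihydro-1-benzofuran-4-yl}-2-[3,5-bis(benzyloxy)phenyl]-4-[4-(benzyloxy)phenyl]-4-oxobutanal F6.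
  - Commercial 4-(benzyloxy)phenylmagnesium bromide with CeCl3 at −78 °C adds to the aldehyde only and gives (3S)-2-{(2S,3S)-6-(benzyloxy)-3-[3,5-bis(benzyloxy)phenyl]-2-[4-(benzyloxy)phenyl]-2,3-dihydro-1-benzofuran-4-yl}-3-[3,5-bis(benzyloxy)phenyl]-1,4-bis[4-(benzyloxy)phenyl]-4-hydroxybutan-1-one F7.
  - TsOH in toluene closes F7 to 25. The 4-alkoxybenzylic carbinol ionises, the ketone oxygen closes on the cation trans to the C4' aryl whatever the carbinol configuration, and loss of the C3' proton gives the enol ether.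

**Step 13.**
- *What may go wrong.* The tetrasubstituted, tetraaryl-flanked enol ether may take up hydrogen slowly. Under forcing, hydrogenolysis of the benzylic C2–O1, C2'–O1' and C5'–O1' bonds would begin. Migration of the double bond on palladium towards C3'=C4' would erase C4'. Hydrogen may also approach from the face of the C4' aryl.
- *Fallback (from 25 to 27).* Ionic hydrogenation of 25 (Et3SiH, CF3CO2H, CH2Cl2, −78 °C) protonates C3' anti to the C4' aryl, and hydride then adds to the C2' oxocarbenium ion anti to the C3' substituent. This gives the same all-cis array in (2S,3S)-6-(benzyloxy)-3-[3,5-bis(benzyloxy)phenyl]-2-[4-(benzyloxy)phenyl]-4-{(2R,3R,4S,5R)-4-[3,5-bis(benzyloxy)phenyl]-2,5-bis[4-(benzyloxy)phenyl]oxolan-3-yl}-2,3-dihydro-1-benzofuran F8. Its benzyl ethers are then removed under 1 atm of H2 on Pd/C in EtOAc–MeOH to give 27.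

**Step 6.**
- *What may go wrong.* Palladation α to the carbonyl of a vinylogous ester is slower than for a plain ketone. Early acetal cleavage would expose an aldehyde to over-oxidation under oxygen at 80 °C. The acid may ionise the C2–O1 bond, although reclosure should return to the trans ring.
- *Fallback (from 15 back to 16).* Kinetic deprotonation at C5 with LiN(i-Pr)2 and trapping with Me3SiCl (THF, −78 °C) gives the cross-conjugated silyl dienol ether {[(2S,3R)-3-[3,5-bis(benzyloxy)phenyl]-2-[4-(benzyloxy)phenyl]-4-(dimethoxymethyl)-2,3,3a,4-tetrahydro-1-benzofuran-6-yl]oxy}trimethylsilane F9. Saegusa–Ito oxidation with Pd(OAc)2 (1 equiv, MeCN, 25 °C, no oxygen) gives the dienone, which tautomerises to 16. Hydrolysis as in step 6 then gives 17.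

**Step 3.**
- *What may go wrong.* The Grignard reagent may deprotonate the acidic C5–H of 5, which is benzylic and leads to an aromatic 2-oxidofuran. This would racemise the only catalyst-set centre of the benzofuran half or shift the double bond out of conjugation.
- *Fallback (from 3 back to 9).*
  - Trans-reduction of 3 with NaAlH2(OCH2CH2OMe)2 (THF, −72 °C) gives methyl (S,E)-4-[4-(benzyloxy)phenyl]-4-hydroxybut-2-enoate F10.
  - Silylation (t-BuMe2SiCl, imidazole, DMF) gives methyl (S,E)-4-[4-(benzyloxy)phenyl]-4-[(tert-butyldimethylsilyl)oxy]but-2-enoate F11. This acyclic enoate has no comparably acidic hydrogen.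
  - Copper-catalysed addition of 7 with Me3SiCl, anti to the silyloxy group, gives methyl (3R,4S)-3-[3,5-bis(benzyloxy)phenyl]-4-[4-(benzyloxy)phenyl]-4-[(tert-butyldimethylsilyl)oxy]butanoate F12.
  - n-Bu4NF followed by a trace of TsOH removes the silyl group and closes the lactone 9.

## Further compounds

F1 | step 5 | (3R,4S)-3-[3,5-bis(benzyloxy)phenyl]-4-[4-(benzyloxy)phenyl]-4-hydroxy-N-methoxy-N-methylbutanamide | CON(C)C(=O)C[C@H](c1cc(OCc2ccccc2)cc(OCc2ccccc2)c1)[C@H](O)c1ccc(OCc2ccccc2)cc1
F2 | step 5 | (3R,4S)-3-[3,5-bis(benzyloxy)phenyl]-4-[4-(benzyloxy)phenyl]-4-[(tert-butyldimethylsilyl)oxy]-N-methoxy-N-methylbutanamide | CON(C)C(=O)C[C@H](c1cc(OCc2ccccc2)cc(OCc2ccccc2)c1)[C@H](O[Si](C)(C)C(C)(C)C)c1ccc(OCc2ccccc2)cc1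
F3 | step 5 | 4-{(1R,2S)-1-[3,5-bis(benzyloxy)phenyl]-2-[4-(benzyloxy)phenyl]-2-[(tert-butyldimethylsilyl)oxy]ethyl}-5-(dimethoxymethyl)cyclohexane-1,3-dione | O=C1CC(=O)C(C(C1)C(OC)OC)[C@H](c1cc(OCc2ccccc2)cc(OCc2ccccc2)c1)[C@H](O[Si](C)(C)C(C)(C)C)c1ccc(OCc2ccccc2)cc1
F4 | step 12 | (E)-1,3-bis(benzyloxy)-5-(2-nitroethenyl)benzene | [O-][N+](=O)/C=C/c1cc(OCc2ccccc2)cc(OCc2ccccc2)c1
F5 | step 12 | (3S)-2-{(2S,3S)-6-(benzyloxy)-3-[3,5-bis(benzyloxy)phenyl]-2-[4-(benzyloxy)phenyl]-2,3-dihydro-1-benzofuran-4-yl}-3-[3,5-bis(benzyloxy)phenyl]-1-[4-(benzyloxy)phenyl]-4-nitrobutan-1-one | O=C(c1ccc(OCc2ccccc2)cc1)C(c1cc(OCc3ccccc3)cc2O[C@H](c3ccc(OCc4ccccc4)cc3)[C@@H](c3cc(OCc4ccccc4)cc(OCc4ccccc4)c3)c12)[C@@H](c1cc(OCc2ccccc2)cc(OCc2ccccc2)c1)C[N+](=O)[O-]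
F6 | step 12 | (2S)-3-{(2S,3S)-6-(benzyloxy)-3-[3,5-bis(benzyloxy)phenyl]-2-[4-(benzyloxy)phenyl]-2,3-dihydro-1-benzofuran-4-yl}-2-[3,5-bis(benzyloxy)phenyl]-4-[4-(benzyloxy)phenyl]-4-oxobutanal | O=C(c1ccc(OCc2ccccc2)cc1)C(c1cc(OCc3ccccc3)cc2O[C@H](c3ccc(OCc4ccccc4)cc3)[C@@H](c3cc(OCc4ccccc4)cc(OCc4ccccc4)c3)c12)[C@@H](c1cc(OCc2ccccc2)cc(OCc2ccccc2)c1)C=O
F7 | step 12 | (3S)-2-{(2S,3S)-6-(benzyloxy)-3-[3,5-bis(benzyloxy)phenyl]-2-[4-(benzyloxy)phenyl]-2,3-dihydro-1-benzofuran-4-yl}-3-[3,5-bis(benzyloxy)phenyl]-1,4-bis[4-(benzyloxy)phenyl]-4-hydroxybutan-1-one | O=C(c1ccc(OCc2ccccc2)cc1)C(c1cc(OCc3ccccc3)cc2O[C@H](c3ccc(OCc4ccccc4)cc3)[C@@H](c3cc(OCc4ccccc4)cc(OCc4ccccc4)c3)c12)[C@@H](c1cc(OCc2ccccc2)cc(OCc2ccccc2)c1)C(O)c1ccc(OCc2ccccc2)cc1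
F8 | step 13 | (2S,3S)-6-(benzyloxy)-3-[3,5-bis(benzyloxy)phenyl]-2-[4-(benzyloxy)phenyl]-4-{(2R,3R,4S,5R)-4-[3,5-bis(benzyloxy)phenyl]-2,5-bis[4-(benzyloxy)phenyl]oxolan-3-yl}-2,3-dihydro-1-benzofuran | c1([C@H]3[C@@H](c4cc(OCc5ccccc5)cc(OCc5ccccc5)c4)[C@H](c4ccc(OCc5ccccc5)cc4)O[C@H]3c3ccc(OCc4ccccc4)cc3)cc(OCc3ccccc3)cc2O[C@H](c3ccc(OCc4ccccc4)cc3)[C@@H](c3cc(OCc4ccccc4)cc(OCc4ccccc4)c3)c12
F9 | step 6 | {[(2S,3R)-3-[3,5-bis(benzyloxy)phenyl]-2-[4-(benzyloxy)phenyl]-4-(dimethoxymethyl)-2,3,3a,4-tetrahydro-1-benzofuran-6-yl]oxy}trimethylsilane | C[Si](C)(C)OC1=CC(C(OC)OC)C2C(=C1)O[C@H](c1ccc(OCc3ccccc3)cc1)[C@H]2c1cc(OCc2ccccc2)cc(OCc2ccccc2)c1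
F10 | step 3 | methyl (S,E)-4-[4-(benzyloxy)phenyl]-4-hydroxybut-2-enoate | COC(=O)/C=C/[C@H](O)c1ccc(OCc2ccccc2)cc1
F11 | step 3 | methyl (S,E)-4-[4-(benzyloxy)phenyl]-4-[(tert-butyldimethylsilyl)oxy]but-2-enoate | COC(=O)/C=C/[C@H](O[Si](C)(C)C(C)(C)C)c1ccc(OCc2ccccc2)cc1
F12 | step 3 | methyl (3R,4S)-3-[3,5-bis(benzyloxy)phenyl]-4-[4-(benzyloxy)phenyl]-4-[(tert-butyldimethylsilyl)oxy]butanoate | COC(=O)C[C@H](c1cc(OCc2ccccc2)cc(OCc2ccccc2)c1)[C@H](O[Si](C)(C)C(C)(C)C)c1ccc(OCc2ccccc2)cc1
A1 | alternative 1 | methyl 2-{3,5-bis(benzyloxy)-2-[3,5-bis(benzyloxy)benzoyl]phenyl}acetate | COC(=O)Cc1cc(OCc2ccccc2)cc(OCc2ccccc2)c1C(=O)c1cc(OCc2ccccc2)cc(OCc2ccccc2)c1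
A2 | alternative 1 | methyl 3-[3,5-bis(benzyloxy)phenyl]-3-oxopropanoate | COC(=O)CC(=O)c1cc(OCc2ccccc2)cc(OCc2ccccc2)c1
A3 | alternative 1 | 3,5-bis(benzyloxy)-2-(trimethylsilyl)phenyl trifluoromethanesulfonate | C[Si](C)(C)c1c(OCc2ccccc2)cc(OCc2ccccc2)cc1OS(=O)(=O)C(F)(F)F
A4 | alternative 2 | (2S,3S)-6-(benzyloxy)-3-[3,5-bis(benzyloxy)phenyl]-2-[4-(benzyloxy)phenyl]-4-{(4R,5R)-4-[3,5-bis(benzyloxy)phenyl]-2,5-bis[4-(benzyloxy)phenyl]-4,5-dihydrofuran-3-yl}-2,3-dihydro-1-benzofuran | c1(C3=C(c4ccc(OCc5ccccc5)cc4)O[C@@H](c4ccc(OCc5ccccc5)cc4)[C@@H]3c3cc(OCc4ccccc4)cc(OCc4ccccc4)c3)cc(OCc3ccccc3)cc2O[C@H](c3ccc(OCc4ccccc4)cc3)[C@@H](c3cc(OCc4ccccc4)cc(OCc4ccccc4)c3)c12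
A5 | alternative 2 | 2-{(2S,3S)-6-(benzyloxy)-3-[3,5-bis(benzyloxy)phenyl]-2-[4-(benzyloxy)phenyl]-2,3-dihydro-1-benzofuran-4-yl}-1-[4-(benzyloxy)phenyl]-2-diazoethan-1-one | O=C(C(=[N+]=[N-])c1cc(OCc5ccccc5)cc2O[C@H](c3ccc(OCc4ccccc4)cc3)[C@@H](c3cc(OCc4ccccc4)cc(OCc4ccccc4)c3)c12)c1ccc(OCc2ccccc2)cc1
A6 | alternative 2 | (E)-1,3-bis(benzyloxy)-5-{2-[4-(benzyloxy)phenyl]ethenyl}benzene | c1ccccc1COc1ccc(/C=C/c2cc(OCc3ccccc3)cc(OCc3ccccc3)c2)cc1
A7 | alternative 3 | (2S,3S)-3-[3,5-bis(benzyloxy)phenyl]-4-{(2R,3R,4S,5R)-4-[3,5-bis(benzyloxy)phenyl]-2,5-bis[4-(benzyloxy)phenyl]oxolan-3-yl}-2-(4-hydroxyphenyl)-2,3-dihydro-1-benzofuran-6-ol | Oc1ccc([C@H]2Oc3cc(O)cc([C@H]4[C@@H](c5cc(OCc6ccccc6)cc(OCc6ccccc6)c5)[C@H](c5ccc(OCc6ccccc6)cc5)O[C@H]4c4ccc(OCc6ccccc6)cc4)c3[C@@H]2c2cc(OCc6ccccc6)cc(OCc6ccccc6)c2)cc1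
A8 | alternative 3 | 4-{(E)-2-[3,5-bis(benzyloxy)phenyl]ethenyl}phenol | Oc1ccc(/C=C/c2cc(OCc3ccccc3)cc(OCc3ccccc3)c2)cc1
A9 | alternative 3 | 5-{(2R,3R,4S,5R)-4-[3,5-bis(benzyloxy)phenyl]-2,5-bis[4-(benzyloxy)phenyl]oxolan-3-yl}benzene-1,3-diol | Oc1cc(O)cc(c1)[C@H]1[C@@H](c2cc(OCc3ccccc3)cc(OCc3ccccc3)c2)[C@H](c2ccc(OCc3ccccc3)cc2)O[C@H]1c1ccc(OCc2ccccc2)cc1
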